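Numbering used throughout: tetralone carbons C1 (carbonyl) to C8a; ring A is the benzene ring (C4a, C5–C8, C8a), ring B the cyclohexanone (C1–C4, C4a, C8a); the naphthalene is C1'–C8a' with C1' bonded to C4, hydroxyl on C4' and methoxy on C8'. Compounds 1–17 are those of the steps below.

## Analysis of the target

Compound 17 is a 4-aryl-1-tetralone. Ring B is fused to ring A, which carries hydroxyls on C7 and C8, and C4 carries a naphthalen-1-yl group with a hydroxyl on C4' and a methoxy on C8'. C4 is the only stereocentre, a doubly benzylic methine of R configuration (C4a outranks C1' because C8a leads to the carbonyl carbon). With nothing to relay from, it has to be set by a reagent or catalyst. The catechol and the 1-naphthol oxidise easily, and the C4–H bond is activated by the para-hydroxynaphthyl group. One methyl ether must survive while three phenols end up free, so the other oxygens need masks that leave under neutral conditions. The 7,8-dioxygenation is the pattern that the usual tetralone closure by acylation does not give, because a 3,4-dioxygenated phenyl ring acylates para to oxygen and gives the 6,7-isomer. The naphthalene is unsymmetrical, and its carbon substituent sits para to the hydroxyl and peri to the methoxy. The strategy rests on two facts: C4 is benzylic to the naphthalene and conjugated through C1'–C4' with the C4' hydroxyl, so a C4 carbinol can ionise to a 1,4-naphthoquinone methide whose exocyclic carbon is C4; and C4a is para to the C7 oxygen and tied to C4 by the chain C3–C2–C1–C8a. The C4–C4a bond can therefore be made by alkylation of ring A with the ketone already on C8a.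

## Retrosynthetic reasoning

**17 to 16.** The two O–benzyl bonds on C7 and C8 are cut last. Benzyl ethers withstand organolithiums at low temperature and Brønsted acid catalysis, and they leave by hydrogenolysis, which touches neither the methyl ether nor C4. The naphthol is left free in 16 because the key step needs it.

**16 to 14 (through 15).** The C4–C4a bond is cut. This removes the stereocentre and ring B together and leaves a racemic C4 carbinol, 14, with the complete carbon skeleton and all four oxygens. Cutting C1–C8a instead would call for acylation ortho to the C8 oxygen against the ring's preference. Cutting C4–C1' would leave a tetralone with no handle at C4. In the forward direction a chiral Brønsted acid has to dehydrate 14 to the planar methide 15, so both enantiomers of 14 converge. It then has to guide C4a onto one face of C4.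

**14 to 13.** The naphthol is masked as a triisopropylsilyl ether until just before the key step. The mask is there because a free para-hydroxybenzylic alcohol would not survive the organometallic steps. It is removed with a fluoride source, not with acid, so that no achiral acid sees the ionisable carbinol.

**13 to 8 and 10 (through 11 and 12).** The aryl–acyl bond C1–C8a is cut to give aryllithium 11 and the γ-lactone 8. The ketone appears only when the lactone is opened, and it stays masked as lactolate 12 until the quench. The alternative of adding a naphthyl organometallic to a keto aldehyde would require chemoselection between two carbonyls, and this route avoids it. Aryllithium 11 comes from bromide 10 by halogen–lithium exchange. Direct ortho-metalation of a bis-benzyl catechol ether is not used, because benzylic deprotonation and Wittig rearrangement would compete.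

**8 to 4 and 5 (through 6 and 7).** The C4–C1' bond is cut to give naphthyllithium 6 and the aldehyde ester 5. Addition to the aldehyde followed by lactonisation of alkoxide 7 delivers both the carbinol and the masked acyl group in one operation. The carbinol is formed racemic, which does not matter because it is planarised later.

**4 to 3, 2 and 1.** The O–Si, C–Br and O–CH3 bonds are cut in turn. The bromine is placed para to the free hydroxyl of 2, which is the strongest donor on the ring system. Compound 2 comes from the symmetrical diol 1 by monoalkylation.

**10 to 9.** The two O–benzyl bonds are cut back to the bromocatechol 9, which already carries the halogen next to the future C8 oxygen.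

## Alternatives that were turned down

**Alternative 1:** This disconnects the naphthalene at C1'–C8a' and C4'–C4a'. In the forward step the aryne A3 adds across the furan ring of the furyl tetralone A2 to give the oxygen-bridged adduct A1. Acid then opens the bridge, and after a hydride shift the oxygen stays on the unsubstituted bridgehead as the C4' naphthol.
- In its favour: the naphthalene is assembled from two monocycles, so no substitution of a preformed naphthol is needed. Rings A and B arrive complete with both oxygens. Both bridgehead epimers converge.
- Against it: the required orientation joins the substituted furan carbon to the aryne carbon next to the methoxy, which is the more crowded pairing. A concerted addition of a 3-alkoxyaryne to a 2-alkylfuran has little built-in bias, so the isomer with the methoxy on the far ring position is expected alongside. Bridge opening passes through a tertiary cation at C1' next to C4, which invites migration of the tetralone substituent or elimination towards C4. Finally, A2 must already be a single enantiomer, so the key step does not address the stereocentre at all.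
- Comparison: this alternative is stronger on the regiochemistry of the naphthalene, which the chosen route entrusts to step 2. In its place the chosen strategy sets C4 and closes ring B in one catalytic operation from a racemic carbinol, and it needs only one step afterwards.

**Alternative 2:** This disconnects ring A at C4a–C8a and C7–C8. In the furan–ynone A5 the furan on the future C4 is the diene and the terminal ynone is the dienophile. The intramolecular cycloaddition closes ring B and the carbocycle of ring A, and the oxygen bridge opens to the C7 phenol A4.
- In its favour: two rings and two C–C bonds form in a reagent-free thermal step, which is more skeletal bonds per step than the chosen key step. The C7 oxygen is placed without ambiguity, and the ketone arises in position.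
- Against it: C8 comes from the alkyne terminus and carries hydrogen in A4. The C8 hydroxyl would have to be introduced late, between the C7 phenol and the acyl-bearing C8a, in competition with the open ortho position C6 and in the presence of an oxidisable naphthyl ether. That costs at least two further steps of doubtful site selectivity. A5 must also already hold C4 as a single enantiomer at a furyl(naphthyl)methine, so a separate asymmetric step is needed.
- Comparison: the alternative wins on bonds formed in the key step. The chosen strategy brings both ring A oxygens in with 10 and creates the stereocentre in the key step itself.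

**Alternative 3:** This disconnects C4a–C5 and C8–C8a, so ring A is grown on a preformed ring B. The hydroxypyrone A7 adds as a diene to the bromoenone A8, and decarboxylation and dehydrobromination of the bridged adduct give the aromatic C8 phenol A6.
- In its favour: C4 is set on a simple six-membered ketone by established desymmetrisation chemistry before any arene chemistry. On this point it is stronger than the chosen route, whose stereo-determining step is untested. The pyrone route also places the C8 hydroxyl next to the carbonyl reliably.
- Against it: the C7 oxygen is missing and needs a late ortho-hydroxylation of the C8 phenol. The C4–H of A8 is γ to the enone carbonyl and can be removed through the dienolate by the base that activates A7, which would erode the configuration. The dienophile carbon that becomes C4a is next to the bulky peri-substituted naphthyl group, so the cycloaddition is hindered. The sequence is also longer (desymmetrisation, enone formation, bromination, cycloaddition, hydroxylation, deprotection).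
- Comparison: the chosen strategy gives up the established stereochemistry. It gains the full oxygenation pattern from the start and a shorter route.

Key step: step 8

Remarks on the chemistry: the sense of induction of the catalyst cannot be assigned in advance. A calibration run settles which enantiomer of the acid is the one that gives the 4R product. Compound 14 is drawn as the open hydroxy ketone; its cyclic hemiketal form would enter the key step through the same methide.

## Route

Step 1
Reactants: 1 naphthalene-1,5-diol
Product: 2 5-methoxynaphthalen-1-ol
Conditions: MeI (1.0 equiv), K2CO3 (1.0 equiv), acetone, reflux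
Reagents that add atoms: iodomethane, CI
Why: Williamson etherification of one of two equivalent naphthol hydroxyls; with one equivalent of iodomethane the monoether should be the main component of a statistical mixture and is separated from diol and diether by its intermediate polarity. Compound 2 is also a catalogue compound, which would save this step.

Step 2
Reactants: 2 5-methoxynaphthalen-1-ol
Product: 3 4-bromo-5-methoxynaphthalen-1-ol
Conditions: N-bromosuccinimide (1.0 equiv), MeCN, −30 to 0 °C, dark
Reagents that add atoms: N-bromosuccinimide, O=C1CCC(=O)N1Br
Why: Electrophilic aromatic bromination; the free hydroxyl is the strongest donor, so the α-position para to it (C4) should be attacked in preference to the ring carrying the methyl ether, as is usual for 1-naphthols in acetonitrile.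

Step 3
Reactants: 3 4-bromo-5-methoxynaphthalen-1-ol
Product: 4 [(4-bromo-5-methoxynaphthalen-1-yl)oxy]tri(propan-2-yl)silane
Conditions: i-Pr3SiCl, imidazole, DMF, rt
Reagents that add atoms: chlorotri(propan-2-yl)silane, CC(C)[Si](Cl)(C(C)C)C(C)C
Why: Imidazole-mediated silylation of the naphthol; the bulky silyl ether should withstand the two organolithium steps and later leaves with fluoride without acid.

Step 4
Reactants: 4 [(4-bromo-5-methoxynaphthalen-1-yl)oxy]tri(propan-2-yl)silane; 5 methyl 4-oxobutanoate
Product: 8 5-{8-methoxy-4-[tri(propan-2-yl)silyloxy]naphthalen-1-yl}oxolan-2-one (racemic), via naphthyllithium 6 (not isolated), via lithium alkoxide ester 7 (not isolated)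
Conditions: n-BuLi, THF, −78 °C; 5, −78 °C to rt; aqueous work-up; pyridinium p-toluenesulfonate (cat.), PhMe, 50 °C
Reagents that add atoms: none
Why: Bromine–lithium exchange gives 6, which is held by the peri methoxy group and adds to the aldehyde of 5 much faster than to the ester; alkoxide 7 then closes onto the ester (5-exo-trig lactonisation), and the mild acid finish completes the closure. The carbinol carbon is formed racemic, which is of no consequence because it is planarised in step 8.

Step 5
Reactants: 9 3-bromobenzene-1,2-diol
Product: 10 1,2-bis(benzyloxy)-3-bromobenzene
Conditions: BnBr (2.2 equiv), K2CO3, DMF, 60 °C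
Reagents that add atoms: benzyl bromide, BrCc1ccccc1
Why: Double Williamson benzylation of the catechol; the benzyl ethers tolerate an aryllithium at −78 °C and Brønsted acid catalysis and leave at the end by hydrogenolysis.

Step 6
Reactants: 10 1,2-bis(benzyloxy)-3-bromobenzene; 8 5-{8-methoxy-4-[tri(propan-2-yl)silyloxy]naphthalen-1-yl}oxolan-2-one
Product: 13 1-[2,3-bis(benzyloxy)phenyl]-4-hydroxy-4-{8-methoxy-4-[tri(propan-2-yl)silyloxy]naphthalen-1-yl}butan-1-one (racemic), via aryllithium 11 (not isolated), via lithium lactolate 12 (not isolated)
Conditions: 10, n-BuLi, THF, −78 °C; then 8, −78 °C; AcOH in THF, −78 °C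
Reagents that add atoms: none
Why: Bromine–lithium exchange at −78 °C outruns benzylic deprotonation and gives 11, which adds once to the lactone carbonyl; lactolate 12 does not release the ketone before the cold proton quench, so a second addition is avoided. This is the standard opening of a lactone to a hydroxy ketone by an aryllithium.

Step 7
Reactants: 13 1-[2,3-bis(benzyloxy)phenyl]-4-hydroxy-4-{8-methoxy-4-[tri(propan-2-yl)silyloxy]naphthalen-1-yl}butan-1-one
Product: 14 1-[2,3-bis(benzyloxy)phenyl]-4-hydroxy-4-(4-hydroxy-8-methoxynaphthalen-1-yl)butan-1-one (racemic)
Conditions: Bu4NF, AcOH (1:1), THF, 0 °C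
Reagents that add atoms: none
Why: Fluoride-induced cleavage of the aryl O–Si bond; acetic acid buffers the naphtholate so that the para-hydroxybenzylic alcohol is not ionised by base before the key step.

Step 8
Reactants: 14 1-[2,3-bis(benzyloxy)phenyl]-4-hydroxy-4-(4-hydroxy-8-methoxynaphthalen-1-yl)butan-1-one
Product: 16 (4R)-7,8-bis(benzyloxy)-4-(4-hydroxy-8-methoxynaphthalen-1-yl)-3,4-dihydronaphthalen-1(2H)-one, via quinone methide 15 (not isolated)
Conditions: 3,3′-bis(2,4,6-triisopropylphenyl)-1,1′-binaphthyl-2,2′-diyl hydrogen phosphate (TRIP, 10 mol %, as whichever enantiomer delivers the 4R product), 5 Å molecular sieves, ClCH2CH2Cl (0.01 M), 40 °C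
Reagents that add atoms: none
Why: Proposed new method: the chiral acid protonates the C4 hydroxyl of 14 and, with push from the para C4' hydroxyl, dehydration gives the 1,4-naphthoquinone methide 15, whose exocyclic carbon is C4, so that both enantiomers of 14 converge on one planar species. Reprotonation at O4' gives a hydrogen-bonded ion pair in which C4 is a stabilised benzylic cation; ring A carbon C4a attacks it to form C4–C4a, and loss of the C4a proton to the phosphate restores both aromatic systems. The closest known reaction type is the chiral phosphoric acid catalysed Friedel–Crafts 1,6-addition of indoles, pyrroles and naphthols to para-quinone methides generated in situ from para-hydroxybenzylic alcohols; intramolecular use of a dialkoxyphenyl ketone as the arene has not been shown. Ring B closes in the 6-exo-trig mode with respect to the C4=C1' bond of the methide, the only ring size that the three-atom tether C3–C2–C1 permits from C8a. C4 is set by the catalyst: the phosphate is anchored through the O4'–H···O–P hydrogen bond, its 2,4,6-triisopropylphenyl groups are expected to screen one face of C4, and the peri methoxy on C8' should hold the alkylidene chain on the C2' side so that one methide geometry is presented; ring A has no hydrogen-bond donor and the ketone cannot serve as a second anchor, so face selection rests on this single contact and the shape of the pocket. The step needs site selectivity, which the substrate secures because C4a is the only ring A carbon that the tether can bring to C4 and it lies para to the C7 ether, where a 2,3-dialkoxyphenyl ketone is expected to be most nucleophilic; it also needs intramolecular to win over intermolecular alkylation, which high dilution favours. Closure through oxygen to a cyclic ether and elimination to the styrene are reversible through the same cation, so the material should drain into the C–C bonded tetralone.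

Step 9
Reactants: 16 (4R)-7,8-bis(benzyloxy)-4-(4-hydroxy-8-methoxynaphthalen-1-yl)-3,4-dihydronaphthalen-1(2H)-one
Product: 17 (4R)-7,8-dihydroxy-4-(4-hydroxy-8-methoxynaphthalen-1-yl)-3,4-dihydronaphthalen-1(2H)-one
Conditions: H2 (1 atm), 10 % Pd/C (palladium on carbon), EtOAc/MeOH, rt; filtration under Ar
Reagents that add atoms: none
Why: Heterogeneous hydrogenolysis of the two benzyl ethers under neutral conditions; the methyl ether and the C4 stereocentre are not affected, and the reaction is stopped after uptake of two equivalents to spare the aryl ketone.

## Compound list

1 | naphthalene-1,5-diol | Oc1cccc2c(O)cccc12 | starting material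
2 | 5-methoxynaphthalen-1-ol | COc1cccc2c(O)cccc12 | intermediate
3 | 4-bromo-5-methoxynaphthalen-1-ol | COc1cccc2c(O)ccc(Br)c12 | intermediate
4 | [(4-bromo-5-methoxynaphthalen-1-yl)oxy]tri(propan-2-yl)silane | COc1cccc2c(O[Si](C(C)C)(C(C)C)C(C)C)ccc(Br)c12 | intermediate
5 | methyl 4-oxobutanoate | COC(=O)CCC=O | starting material
6 | {8-methoxy-4-[tri(propan-2-yl)silyloxy]naphthalen-1-yl}lithium | COc1cccc2c(O[Si](C(C)C)(C(C)C)C(C)C)ccc([Li])c12 | intermediate
7 | lithium 4-methoxy-1-{8-methoxy-4-[tri(propan-2-yl)silyloxy]naphthalen-1-yl}-4-oxobutan-1-olate (racemic) | COc1cccc2c(O[Si](C(C)C)(C(C)C)C(C)C)ccc(C(O[Li])CCC(=O)OC)c12 | intermediate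
8 | 5-{8-methoxy-4-[tri(propan-2-yl)silyloxy]naphthalen-1-yl}oxolan-2-one (racemic) | COc1cccc2c(O[Si](C(C)C)(C(C)C)C(C)C)ccc(C3CCC(=O)O3)c12 | intermediate
9 | 3-bromobenzene-1,2-diol | Oc1cccc(Br)c1O | starting material
10 | 1,2-bis(benzyloxy)-3-bromobenzene | Brc1cccc(OCc2ccccc2)c1OCc1ccccc1 | intermediate
11 | [2,3-bis(benzyloxy)phenyl]lithium | [Li]c1cccc(OCc2ccccc2)c1OCc1ccccc1 | intermediate
12 | lithium 2-[2,3-bis(benzyloxy)phenyl]-5-{8-methoxy-4-[tri(propan-2-yl)silyloxy]naphthalen-1-yl}oxolan-2-olate (racemic, both diastereomers) | COc1cccc2c(O[Si](C(C)C)(C(C)C)C(C)C)ccc(C3CCC(O[Li])(c4cccc(OCc5ccccc5)c4OCc4ccccc4)O3)c12 | intermediate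
13 | 1-[2,3-bis(benzyloxy)phenyl]-4-hydroxy-4-{8-methoxy-4-[tri(propan-2-yl)silyloxy]naphthalen-1-yl}butan-1-one (racemic) | COc1cccc2c(O[Si](C(C)C)(C(C)C)C(C)C)ccc(C(O)CCC(=O)c3cccc(OCc4ccccc4)c3OCc3ccccc3)c12 | intermediate
14 | 1-[2,3-bis(benzyloxy)phenyl]-4-hydroxy-4-(4-hydroxy-8-methoxynaphthalen-1-yl)butan-1-one (racemic) | COc1cccc2c(O)ccc(C(O)CCC(=O)c3cccc(OCc4ccccc4)c3OCc3ccccc3)c12 | intermediate
15 | 1-[2,3-bis(benzyloxy)phenyl]-4-(8-methoxy-4-oxonaphthalen-1(4H)-ylidene)butan-1-one (alkene geometry not fixed) | COc1cccc2C(=O)C=CC(=CCCC(=O)c3cccc(OCc4ccccc4)c3OCc3ccccc3)c12 | intermediate
16 | (4R)-7,8-bis(benzyloxy)-4-(4-hydroxy-8-methoxynaphthalen-1-yl)-3,4-dihydronaphthalen-1(2H)-one | COc1cccc2c(O)ccc([C@H]3CCC(=O)c4c3ccc(OCc3ccccc3)c4OCc3ccccc3)c12 | intermediate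
17 | (4R)-7,8-dihydroxy-4-(4-hydroxy-8-methoxynaphthalen-1-yl)-3,4-dihydronaphthalen-1(2H)-one | COc1cccc2c(O)ccc([C@H]3CCC(=O)c4c3ccc(O)c4O)c12 | target

## Step count and least certain steps

Total: 9 steps. Longest linear sequence: 8 steps (1 to 2, 3, 4, 8, 13, 14, 16, 17; steps 1–4 and 6–9).

**Step 8 (key step).** Two things are most likely to go wrong.
- Slow ring closure: C4a is ortho to the acyl group. The methide could then be consumed by intermolecular alkylation of the naphthol ring of another molecule, or stay parked as the cyclic ether or styrene.
- Weak face selection: the catalyst holds the substrate only through the remote O4' hydrogen bond.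

A more acidic chiral N-triflyl phosphoramide on the same binaphthyl backbone, of the appropriate hand, would be the first adjustment of conditions.

Fallback, from 14 back to 16: 14 is cyclised without chiral control by p-TsOH·H2O (20 mol %) in hexafluoropropan-2-ol at 40 °C. This is the known dehydrative Friedel–Crafts cyclialkylation of benzylic carbinols, in a medium that stabilises the cation and tolerates weak arene nucleophiles. It gives racemic 7,8-bis(benzyloxy)-4-(4-hydroxy-8-methoxynaphthalen-1-yl)-3,4-dihydronaphthalen-1(2H)-one F1. The enantiomers are then separated by preparative chromatography on a chiral stationary phase, and the 4R enantiomer is 16. Half of the material is lost.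

**Step 2.** Bromination may go to the wrong site (ortho to the hydroxyl, or in the ring carrying the methyl ether) or go twice, because both rings are activated and the para position is crowded by the peri methoxy.

Fallback, from 2 back to 6: 2 is silylated as in step 3 to [(5-methoxynaphthalen-1-yl)oxy]tri(propan-2-yl)silane F2. F2 is lithiated with t-BuLi in cyclohexane at rt. 1-Methoxynaphthalenes are known to be metalated at the peri position under these conditions through coordination to the methoxy oxygen. Here that position is C4 of F2, which is also para to the silyloxy group. Naphthyllithium 6 is thus formed without any halogenation and is carried into step 4 after dilution with THF and cooling.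

**Step 6.** Over-addition may occur if lactolate 12 collapses to the ketone before the quench. Enolisation of the lactone and benzylic metalation with Wittig rearrangement of 11 on warming are the other risks.

Fallback, from 8 back to 14: lactone 8 is opened with N,O-dimethylhydroxylamine hydrochloride and i-PrMgCl to 4-hydroxy-N-methoxy-N-methyl-4-{8-methoxy-4-[tri(propan-2-yl)silyloxy]naphthalen-1-yl}butanamide F3. The hydroxyl is capped with Et3SiCl and imidazole to give N-methoxy-4-{8-methoxy-4-[tri(propan-2-yl)silyloxy]naphthalen-1-yl}-N-methyl-4-(triethylsilyloxy)butanamide F4. Aryllithium 11 adds to the Weinreb amide, whose chelated adduct cannot add twice, to give 1-[2,3-bis(benzyloxy)phenyl]-4-{8-methoxy-4-[tri(propan-2-yl)silyloxy]naphthalen-1-yl}-4-(triethylsilyloxy)butan-1-one F5. Bu4NF with AcOH then removes both silyl groups and gives 14.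

**Step 9.** Over-reduction of the aryl ketone, or slow cleavage of the hindered C8 benzyl ether that forces longer exposure, is the main risk. The free catechol is also air-sensitive on work-up.

Fallback, from 16 to 17: the benzyl ethers are cleaved by BCl3 with pentamethylbenzene as benzyl-cation scavenger in CH2Cl2 at −78 °C. This is a Lewis acid cleavage instead of a reduction, and it leaves the ketone and the unchelated methyl ether alone. No new compound lies on the way.

## Further compounds

F1 | step 8 | rac-7,8-bis(benzyloxy)-4-(4-hydroxy-8-methoxynaphthalen-1-yl)-3,4-dihydronaphthalen-1(2H)-one | COc1cccc2c(O)ccc(C3CCC(=O)c4c3ccc(OCc3ccccc3)c4OCc3ccccc3)c12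
F2 | step 2 | [(5-methoxynaphthalen-1-yl)oxy]tri(propan-2-yl)silane | COc1cccc2c(O[Si](C(C)C)(C(C)C)C(C)C)cccc12
F3 | step 6 | 4-hydroxy-N-methoxy-N-methyl-4-{8-methoxy-4-[tri(propan-2-yl)silyloxy]naphthalen-1-yl}butanamide (racemic) | COc1cccc2c(O[Si](C(C)C)(C(C)C)C(C)C)ccc(C(O)CCC(=O)N(C)OC)c12
F4 | step 6 | N-methoxy-4-{8-methoxy-4-[tri(propan-2-yl)silyloxy]naphthalen-1-yl}-N-methyl-4-(triethylsilyloxy)butanamide (racemic) | COc1cccc2c(O[Si](C(C)C)(C(C)C)C(C)C)ccc(C(CCC(=O)N(C)OC)O[Si](CC)(CC)CC)c12
F5 | step 6 | 1-[2,3-bis(benzyloxy)phenyl]-4-{8-methoxy-4-[tri(propan-2-yl)silyloxy]naphthalen-1-yl}-4-(triethylsilyloxy)butan-1-one (racemic) | COc1cccc2c(O[Si](C(C)C)(C(C)C)C(C)C)ccc(C(CCC(=O)c3cccc(OCc4ccccc4)c3OCc3ccccc3)O[Si](CC)(CC)CC)c12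
F0 | step 9 | none | none
A1 | alternative 1 | 7,8-bis(benzyloxy)-4-(8-methoxy-1,4-dihydro-1,4-epoxynaphthalen-1-yl)-3,4-dihydronaphthalen-1(2H)-one, C4 as in the target, either bridgehead configuration | COc1cccc2c1C1([C@H]3CCC(=O)c4c3ccc(OCc3ccccc3)c4OCc3ccccc3)OC2C=C1
A2 | alternative 1 | 7,8-bis(benzyloxy)-4-(furan-2-yl)-3,4-dihydronaphthalen-1(2H)-one, C4 as in the target | o1cccc1[C@H]1CCC(=O)c2c1ccc(OCc1ccccc1)c2OCc1ccccc1
A3 | alternative 1 | 3-methoxybenzyne | COC1=CC=CC#C1
A4 | alternative 2 | 4-[4-(benzyloxy)-8-methoxynaphthalen-1-yl]-7-hydroxy-3,4-dihydronaphthalen-1(2H)-one, C4 as in the target | COc1cccc2c(OCc3ccccc3)ccc([C@H]3CCC(=O)c4c3ccc(O)c4)c12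
A5 | alternative 2 | 5-[4-(benzyloxy)-8-methoxynaphthalen-1-yl]-5-(furan-2-yl)pent-1-yn-3-one, C5 configured to give C4 of the target | COc1cccc2c(OCc3ccccc3)ccc([C@@H](CCC(=O)C#C)c3ccco3)c12
A6 | alternative 3 | 4-[4-(benzyloxy)-8-methoxynaphthalen-1-yl]-8-hydroxy-3,4-dihydronaphthalen-1(2H)-one, C4 as in the target | COc1cccc2c(OCc3ccccc3)ccc([C@H]3CCC(=O)c4c3cccc4O)c12
A7 | alternative 3 | 3-hydroxy-2H-pyran-2-one | O=C1OC=CC=C1O
A8 | alternative 3 | 4-[4-(benzyloxy)-8-methoxynaphthalen-1-yl]-2-bromocyclohex-2-en-1-one, C4 configured to give C4 of the target | O=C1CC[C@H](c2ccc(OCc3ccccc3)c3cccc(OC)c23)C=C1Br
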